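Amounts were what I had to go on: in each earlier run, the substrate gone and the target found, the difference having gone to self-condensation product.

common to all: substrate 13 mM

|  | free catalyst | added ligand | temperature | remark | time |
|---|---|---|---|---|---|
| larch | 0.06 mol% | 38 µM | 85 °C | run made earlier |  |
| birch | 0.24 mol% | 38 µM | 105 °C | run made earlier |  |
| ash | 0.12 mol% | 57 µM | 85 °C | run made earlier |  |
| south-west | 0.12 mol% | 38 µM | 90 °C |  | 40 h |
| south-east | 0.12 mol% | 38 µM | 120 °C |  | 40 h |
| north-east | 0.12 mol% | 38 µM | 105 °C |  | 40 h |

- larch (time / h: target / %, substrate / %): 8.00: 2.4, 51.1; 15.0: 2.3, 35.8; 25.0: 5.1, 25.7; 30.0: 4.3, 21.3; 40.0: 5.0, 16.1; 50.0: 4.5, 13.0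
- birch (time / h: target / %, substrate / %): 4.00: 18.6, 34.0; 8.00: 22.1, 19.1; 12.0: 24.2, 14.2; 15.0: 25.4, 10.7; 20.0: 26.1, 8.2; 25.0: 27.4, 7.0
- ash (time / h: target / %, substrate / %): 4.00: 2.0, 66.8; 8.00: 2.7, 50.0; 15.0: 5.3, 34.0; 25.0: 6.8, 23.7; 50.0: 8.8, 13.6

(readings scatter by 0.5 percentage points)

* which flask leads in amount of target, in percent of the substrate charged ("all alike" within 1.5 percentage points) (south-west / south-east / north-east / all alike)
* how much target is there at the end, in percent of the substrate charged: south-west
* how much target is there at the end, in percent of the substrate charged: south-east
* how much target is there at the end, in percent of the substrate charged: north-east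

- a species is counted by the substrate in it: one self-condensation product counts as two
- the analysis behind the earlier runs scatters by 0.5 percentage points, standard deviation
- steps thought possible: 2 free catalyst -> spent catalyst; substrate + free catalyst -> free catalyst + target; 2 substrate -> self-condensation product; free catalyst + added ligand <-> idle complex

The last birch reading gave me 4.79, my waste ratio: substrate gone without becoming target, per part of target, rescaled in inverse proportion to the loading so that each run speaks for 0.12 mol%. It is the inverse of a selectivity factor, and target as a share of substrate used is one over one plus this ratio.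

At 85 °C, the last readings gave 9.17 for larch and 8.82 for ash, but the readings at 25.0 h gave 6.78 and 10.2, further apart, and ash also held 57 µM of added ligand against 38 µM in larch, so this pair did not prove the rescaling, which I kept as an assumption. For the reckoning I took ash, whose last target reading of 8.8% stood higher above the scatter of 0.5 percentage points than the 4.5% of larch, although its ligand charge differs from the 38 µM of the three asked flasks. Within birch, the first reading gave 5.10 against 4.79 at the last. Still, one number was not enough: it needs a temperature rule, and it says nothing of substrate remaining, of which larch still held 13.0% at its last reading.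

I let the ratio change by the same factor per degree from ash to birch. That gave 7.57 for south-west, 4.79 for north-east and 3.03 for south-east, the lowest. The target shares of substrate used were therefore 11.7%, 17.3% and 24.8%, with south-east ahead.

The forecast said all alike, with 14.5%, 16% and 15.5% for south-west, north-east and south-east, holding that “faster dimerisation offsets the faster catalysis”. My reckoning parted from it at south-east.

    2 free catalyst → spent catalyst (k = 3990 L mol⁻¹ h⁻¹, Ea = 61.0 kJ mol⁻¹)
    substrate + free catalyst → free catalyst + target (k = 1970 L mol⁻¹ h⁻¹, Ea = 76.0 kJ mol⁻¹)
    2 substrate → self-condensation product (k = 5.96 L mol⁻¹ h⁻¹, Ea = 64.0 kJ mol⁻¹)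
    free catalyst + added ligand ⇌ idle complex (K = 43000 L mol⁻¹, k = 67100 L mol⁻¹ h⁻¹, Ea = 37.0 kJ mol⁻¹, ΔH = −55.0 kJ mol⁻¹)
    (constants at 90 °C)

South-east led with 24.1% of target, against 18.9% in north-east and 12.4% in south-west. In north-east, self-condensation used substrate at 4.3 times the rate of the catalytic step at the start, and the end amounts give a waste ratio of 4.04, against the 4.79 read from birch. The neighbour of north-east with 0.2 mol% of free catalyst, rescaled from birch to 2.87 and with 4.2% of its substrate left, reckons to 24.8% of target, and it held 25.5%.

Readings and results stem from a simulated flask for substances that don't exist; noise was put on by code.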